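**Retrosynthetic overview**
1. Target 13 ⇒ enol 10 + acid 11 (C-acylation at C7 of the enolised 1,3-dione of ring A). Enol 10 ⇒ vinylogous methyl ester 9.
2. Enabling feature: in the 2H-pyran ring, O1–C8a=C4a–C4=C3 is atom for atom a furan fused to ring A, and the sixth atom, C2, is a CMe2 carbon. The pyran is the closed valence isomer of the Z-dienone O=C8a–C4a=C4–C3=CMe2, and the prenyl chain on C5 ends in the same =CMe2 unit.
3. 9 ⇒ furan aldehyde 5. Oxidative opening of the furan, a twofold isopropylidene Wittig olefination and oxa-6π closure expand the five-membered ring to the six-membered one and complete the prenyl group in the same flask.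
4. 5 ⇒ 4 ⇒ 3. Furan carbons C2/C3 and the CH2CHO arm are the two halves of a cyclohexene ring that is not in the target. That ring is made by an enantioselective Diels–Alder reaction of quinone 1 with butadiene 2, which sets the quaternary C5, and is then cleaved by ozonolysis.
5. Order of rings: ring A (present in 1), temporary carbocycle (made in step 1, cleaved in step 2), furan (step 3), 2H-pyran (step 4).

Key step: step 4

Assumption: the (R)-configured oxazaborolidinium ion is taken to expose the Re face at C6 of 1, as it does for other dienophiles bound through a carbonyl group with an α-C–H contact; if the adduct proved antipodal, the (S)-catalyst would be used with nothing else changed.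

Step 1
Reactants: 1 2-methoxy-5-methyl-1,4-benzoquinone; 2 buta-1,3-diene
Product: 3 (4aS,8aR)-2-methoxy-4a-methyl-4a,5,8,8a-tetrahydronaphthalene-1,4-dione
Conditions: (R)-3,3-diphenyl-1-(2-methylphenyl)tetrahydro-1H,3H-pyrrolo[1,2-c][1,3,2]oxazaborole (20 mol %), Tf2NH (18 mol %), CH2Cl2, −78 → −20 °C
Reagents that add atoms: none
Why: Enantioselective Diels–Alder reaction in which the cationic oxazaborolidine activates a quinone carbonyl, the methoxy group deactivates C2=C3 so that only the methyl-bearing C5=C6 bond reacts, suprafacial addition makes the ring fusion cis, and shielding of one quinone face by a catalyst phenyl group sends the diene to the C6-Re/C5-Si face, which sets the quaternary carbon as S (and C8a as R).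

Step 2
Reactants: 3 (4aS,8aR)-2-methoxy-4a-methyl-4a,5,8,8a-tetrahydronaphthalene-1,4-dione
Product: 4 2,2'-[(1S,2R)-4-methoxy-1-methyl-3,6-dioxocyclohex-4-ene-1,2-diyl]diacetaldehyde
Conditions: O3, CH2Cl2–MeOH, NaHCO3, Sudan red 7B as end-point indicator, −78 °C; then Me2S, −78 → 23 °C
Reagents that add atoms: ozone, [O-][O+]=O
Why: Ozonolysis with reductive work-up, in which the isolated cis-disubstituted alkene of the temporary ring is far more electron-rich than the doubly acceptor-substituted methoxy enedione alkene, so titration to the indicator end point should cleave it alone and leave both stereocentres untouched.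

Step 3
Reactants: 4 2,2'-[(1S,2R)-4-methoxy-1-methyl-3,6-dioxocyclohex-4-ene-1,2-diyl]diacetaldehyde
Product: 5 [(4S)-7-methoxy-4-methyl-5-oxo-4,5-dihydro-1-benzofuran-4-yl]acetaldehyde
Conditions: p-TsOH·H2O (5 mol %), 4 Å molecular sieves, toluene, 23 → 50 °C
Reagents that add atoms: none
Why: Paal–Knorr furan synthesis, in which only the arm on C2 stands 1,4 to an enolisable ketone, so acid-catalysed cyclodehydration should turn that arm and the C3 carbonyl into an aromatic furan (erasing the tertiary stereocentre), whereas the arm on the quaternary carbon cannot aromatise and stays a free aldehyde.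

Step 4
Reactants: 5 [(4S)-7-methoxy-4-methyl-5-oxo-4,5-dihydro-1-benzofuran-4-yl]acetaldehyde; 6 isopropyltriphenylphosphonium iodide
Product: 9 (5S)-8-methoxy-2,2,5-trimethyl-5-(3-methylbut-2-en-1-yl)-2H-chromen-6(5H)-one, via cis-enedial 7 (not isolated), via Z-dienone 8 (not isolated)
Conditions: (a) dimethyldioxirane (1.05 equiv, acetone solution), CH2Cl2, −40 → 0 °C, then cold evaporation; (b) 6 (2.4 equiv), n-BuLi (2.3 equiv), THF, 0 °C, then crude 7 added at −78 °C, warm to 23 °C
Reagents that add atoms: none
Why: Proposed new method: one equivalent of dimethyldioxirane should transfer oxygen to the unsubstituted C2=C3 edge of the furan of 5, which unzips to cis-enedial 7, in which the former furan oxygen is now the ring A carbonyl and the Z geometry is inherited from the ring (closest known reaction type: dioxirane or peracid oxidation of furans to cis-enediones, the opening move of the Achmatowicz ring expansion). The non-stabilised ylide made from 6 then olefinates both aldehydes in Wittig reactions, so the saturated arm becomes the prenyl group, the enal becomes Z-dienone 8, and the oxygen brought in by the oxidant leaves again on phosphorus. Dienone 8 is a 1-oxatriene held s-cis by ring A and should close on warming by a thermal disrotatory oxa-6π electrocyclisation that forms the O–CMe2 bond and the six-membered 2H-pyran, as dienones from Knoevenagel condensations of enals are known to do, the closed form being favoured by the gem-dimethyl terminus and by relief of allylic strain against the quaternary carbon. In sum all five furan atoms are kept and one isopropylidene carbon is inserted between the oxygen and the former furan C2, a ring expansion from five to six atoms. No stereocentre is created, and the quaternary centre has no acidic hydrogen and no retro-aldol path, so its configuration is carried through. The step needs furan-over-enone-and-aldehyde selectivity in the oxidation, secured by the push-pull deactivation of the methoxy enone and by limiting the oxidant at low temperature, and aldehyde-over-ketone selectivity in the olefination, secured because one ketone is a vinylogous ester flanked by the quaternary carbon and the other a hindered cross-conjugated carbonyl.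

Step 5
Reactants: 9 (5S)-8-methoxy-2,2,5-trimethyl-5-(3-methylbut-2-en-1-yl)-2H-chromen-6(5H)-one
Product: 10 (5S)-8-hydroxy-2,2,5-trimethyl-5-(3-methylbut-2-en-1-yl)-2H-chromen-6(5H)-one
Conditions: LiOH (3 equiv), THF–H2O, 45 °C; then 1 M HCl to pH 3
Reagents that add atoms: lithium hydroxide, [Li+].[OH-]
Why: Addition–elimination hydrolysis of a vinylogous methyl ester, in which hydroxide attacks C8, methoxide leaves and the delocalised enolate of the 1,3-dione protects the product from further attack, while the prenyl group, the 2H-pyran and the non-enolisable quaternary centre are inert to aqueous base.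

Step 6
Reactants: 10 (5S)-8-hydroxy-2,2,5-trimethyl-5-(3-methylbut-2-en-1-yl)-2H-chromen-6(5H)-one; 11 3-phenylpropanoic acid
Product: 13 (5S)-8-hydroxy-2,2,5-trimethyl-5-(3-methylbut-2-en-1-yl)-7-(3-phenylpropanoyl)-2H-chromen-6(5H)-one, via enol ester 12 (not isolated)
Conditions: DCC (1.2 equiv), DMAP (1.2 equiv), CH2Cl2, 0 → 23 °C
Reagents that add atoms: none
Why: Carbodiimide-mediated O-acylation followed by DMAP-mediated O-to-C acyl migration, the standard C-acylation of cyclic 1,3-diones, in which the acyl group ends on C7 because the enolised triketone with its internal hydrogen bond is the thermodynamic sink and no stereocentre is touched.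

**Compound list**
1 | 2-methoxy-5-methyl-1,4-benzoquinone | COC1=CC(=O)C(C)=CC1=O | starting material
2 | buta-1,3-diene | C=CC=C | starting material
3 | (4aS,8aR)-2-methoxy-4a-methyl-4a,5,8,8a-tetrahydronaphthalene-1,4-dione | C1=CC[C@]2(C)C(=O)C=C(OC)C(=O)[C@@H]2C1 | intermediate
4 | 2,2'-[(1S,2R)-4-methoxy-1-methyl-3,6-dioxocyclohex-4-ene-1,2-diyl]diacetaldehyde | O=CC[C@]1(C)C(=O)C=C(OC)C(=O)[C@@H]1CC=O | intermediate
5 | [(4S)-7-methoxy-4-methyl-5-oxo-4,5-dihydro-1-benzofuran-4-yl]acetaldehyde | O=CC[C@]1(C)C(=O)C=C(OC)c2occc12 | intermediate
6 | isopropyltriphenylphosphonium iodide | CC(C)[P+](c1ccccc1)(c1ccccc1)c1ccccc1.[I-] | starting material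
7 | (2Z)-2-[(6S)-3-methoxy-6-methyl-2,5-dioxo-6-(2-oxoethyl)cyclohex-3-en-1-ylidene]acetaldehyde (cis-enedial) | O=CC[C@]1(C)C(=O)C=C(OC)C(=O)/C1=C\C=O | intermediate
8 | (5S,6Z)-2-methoxy-5-methyl-5-(3-methylbut-2-en-1-yl)-6-(3-methylbut-2-en-1-ylidene)cyclohex-2-ene-1,4-dione (Z-dienone) | CC(C)=CC[C@]1(C)C(=O)C=C(OC)C(=O)/C1=C\C=C(C)C | intermediate
9 | (5S)-8-methoxy-2,2,5-trimethyl-5-(3-methylbut-2-en-1-yl)-2H-chromen-6(5H)-one | CC(C)=CC[C@]1(C)C(=O)C=C(OC)C2=C1C=CC(C)(C)O2 | intermediate
10 | (5S)-8-hydroxy-2,2,5-trimethyl-5-(3-methylbut-2-en-1-yl)-2H-chromen-6(5H)-one | CC(C)=CC[C@]1(C)C(=O)C=C(O)C2=C1C=CC(C)(C)O2 | intermediate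
11 | 3-phenylpropanoic acid | O=C(O)CCc1ccccc1 | starting material
12 | (5S)-2,2,5-trimethyl-5-(3-methylbut-2-en-1-yl)-6-oxo-5,6-dihydro-2H-chromen-8-yl 3-phenylpropanoate (enol ester) | CC(C)=CC[C@]1(C)C(=O)C=C(OC(=O)CCc2ccccc2)C2=C1C=CC(C)(C)O2 | intermediate
13 | (5S)-8-hydroxy-2,2,5-trimethyl-5-(3-methylbut-2-en-1-yl)-7-(3-phenylpropanoyl)-2H-chromen-6(5H)-one | CC(C)=CC[C@]1(C)C(=O)C(C(=O)CCc2ccccc2)=C(O)C2=C1C=CC(C)(C)O2 | target

Total step count: 6. Longest linear sequence: 6 steps (1 → 13).

**Steps most likely to fail**

1. **Step 4.**
   - What may go wrong: the conjugated furan may be oxidised too slowly, so that attack on the methoxy enone or on the aldehyde competes. The basic ylide may also add in conjugate fashion to the enedial or enolise it before olefination.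
   - Fallback: it sets out from 4 and comes back at 9, using known chemistry only. Dialdehyde 4 is olefinated twice with the ylide from 6 (THF, −78 → 0 °C) to give (5S,6R)-2-methoxy-5-methyl-5,6-bis(3-methylbut-2-en-1-yl)cyclohex-2-ene-1,4-dione F1. DDQ (1,4-dioxane, 60–80 °C) then abstracts hydride from the allylic CH2 of the C6 prenyl group in the enol form of this compound. That leads through 8 to 9, as in the known oxidative cyclisation of ortho-prenyl phenols and prenylated hydroxyquinones to 2,2-dimethyl-2H-chromenes.

2. **Step 1.**
   - What may go wrong: facial selectivity may be poor if the catalyst binds both carbonyl groups competitively, and butadiene may add sluggishly to the trisubstituted quinone double bond.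
   - Fallback: it sets out from 1 and comes back at 5.
     - A BF3·OEt2-promoted formal [3+2] addition of ethyl vinyl ether to 1 (CH2Cl2, −78 °C) gives 2-ethoxy-7-methoxy-4-methyl-2,3-dihydro-1-benzofuran-5-ol F2.
     - p-TsOH in warm toluene aromatises it to 7-methoxy-4-methyl-1-benzofuran-5-ol F3.
     - An asymmetric Tsuji–Trost allylic dearomatisation follows, with allyl methyl carbonate, the zerovalent palladium source Pd2(dba)3·CHCl3 and N,N'-[(1R,2R)-cyclohexane-1,2-diyl]bis[2-(diphenylphosphino)benzamide], or its mirror image if that gives the S product. It delivers (4S)-4-allyl-7-methoxy-4-methyl-1-benzofuran-5(4H)-one F4. This reaction type is known for 1-alkyl-2-naphthols, and here the furan plays the part of the second benzene ring.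
     - Lemieux–Johnson cleavage (OsO4 cat., NaIO4, 2,6-lutidine, dioxane–H2O) then gives 5.

3. **Step 3.**
   - What may go wrong: intramolecular aldol condensation between the two aldehyde arms may outrun furan formation, or the enol may close onto the wrong arm.
   - Fallback: it sets out from 4 and comes back at 5.
     - Both aldehydes are first masked with HC(OMe)3 and CSA in MeOH at 0 °C, which closes the aldol channel and gives (4S)-4-(2,2-dimethoxyethyl)-2,7-dimethoxy-4-methyl-2,3-dihydro-1-benzofuran-5(4H)-one F5 (mixture at the acetal carbon).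
     - p-TsOH in toluene at 80 °C eliminates methanol from the cyclic acetal to give (4S)-4-(2,2-dimethoxyethyl)-7-methoxy-4-methyl-1-benzofuran-5(4H)-one F6.
     - 1 M HCl in THF unmasks the side-chain aldehyde to give 5.

**Further compounds**
F1 | step 4 | (5S,6R)-2-methoxy-5-methyl-5,6-bis(3-methylbut-2-en-1-yl)cyclohex-2-ene-1,4-dione | CC(C)=CC[C@]1(C)C(=O)C=C(OC)C(=O)[C@@H]1CC=C(C)C
F2 | step 1 | 2-ethoxy-7-methoxy-4-methyl-2,3-dihydro-1-benzofuran-5-ol (racemic) | CCOC1Cc2c(C)c(O)cc(OC)c2O1
F3 | step 1 | 7-methoxy-4-methyl-1-benzofuran-5-ol | Cc1c(O)cc(OC)c2occc12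
F4 | step 1 | (4S)-4-allyl-7-methoxy-4-methyl-1-benzofuran-5(4H)-one | C=CC[C@]1(C)C(=O)C=C(OC)c2occc12
F5 | step 3 | (4S)-4-(2,2-dimethoxyethyl)-2,7-dimethoxy-4-methyl-2,3-dihydro-1-benzofuran-5(4H)-one | COC(OC)C[C@]1(C)C(=O)C=C(OC)C2=C1CC(OC)O2
F6 | step 3 | (4S)-4-(2,2-dimethoxyethyl)-7-methoxy-4-methyl-1-benzofuran-5(4H)-one | COC(OC)C[C@]1(C)C(=O)C=C(OC)c2occc12
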